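**Strategy**

Everything rests on treating the oxolane (O1, C2 aryl, C3 with hydroxymethyl C6, C4 with benzyl carbon C7, C5) as a reduced γ-lactone whose carbonyl is C5 and whose ring CH2 is C6, and on adding a provisional C2–C4 bond so that C2, C3 and C4 form a cyclopropane. The feature used is the 1,3-relationship of benzylic, cation-stabilising C2 and C4, which is enolisable once C5 is a carbonyl. A single enantioselective carbene addition forms C3–C4 and C2–C4, closes the three-membered ring and the lactone, and sets C3. Its precursor is (Z)-3-(3,4,5-trimethoxyphenyl)allyl diazoacetate. Ring opening by methanol at C2, trans benzylation at C4, reduction and acid-mediated closure complete the route.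

Key step: step 5

Assumption: Rh2(5R-MEPY)4 is taken as the catalyst enantiomer that gives the (1S,5R,6S) lactone, by analogy with the facial sense known for simpler allylic diazoacetates; if the sense proves opposite, the 5S catalyst is used.

Remark: the methoxy lactone and its successors are drawn as the C2 epimer expected from backside attack; the other C2 epimer would serve equally, because C2 is re-formed in the last step.

Design notes: the Z alkene is kept in the precursor even though only C3 survives from the key step, because cis-disubstituted allylic diazoacetates are the class on which chiral dirhodium carboxamidates discriminate alkene faces best. The diazoacetate is made by the ditosylhydrazine route at 0 °C, which avoids heating the Z alkene. An aryl iodide is used so that the alkyne coupling runs at room temperature. The bicyclic lactone required is the (1S,5R,6S) enantiomer; its C5 becomes C3 (R) of the target.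

**Route**

Step 1
Reactants: 1 5-iodo-1,2,3-trimethoxybenzene; 2 prop-2-yn-1-ol
Product: 3 3-(3,4,5-trimethoxyphenyl)prop-2-yn-1-ol
Conditions: Pd(PPh3)2Cl2 (2 mol%), CuI (4 mol%), Et3N, THF, rt
Reagents that add atoms: none
Why: Sonogashira coupling of an aryl iodide with a terminal alkyne runs at room temperature and tolerates the free propargylic hydroxyl and the electron-rich ring.

Step 2
Reactants: 3 3-(3,4,5-trimethoxyphenyl)prop-2-yn-1-ol
Product: 4 (Z)-3-(3,4,5-trimethoxyphenyl)prop-2-en-1-ol
Conditions: H2 (1 atm), 5% Pd/CaCO3 poisoned with Pb(OAc)2, quinoline, EtOAc, rt, stopped after one equivalent of H2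
Reagents that add atoms: none
Why: Lindlar semihydrogenation delivers both hydrogens to one face of the alkyne on the poisoned palladium surface, giving the Z alkene, while quinoline restrains over-reduction and Z-to-E drift.

Step 3
Reactants: 4 (Z)-3-(3,4,5-trimethoxyphenyl)prop-2-en-1-ol; 5 bromoacetyl bromide
Product: 6 (Z)-3-(3,4,5-trimethoxyphenyl)prop-2-en-1-yl bromoacetate
Conditions: NaHCO3, MeCN, 0 °C
Reagents that add atoms: none
Why: O-acylation of the primary allylic alcohol by the acid bromide is fast at 0 °C, and the bicarbonate buffer keeps the acid-sensitive Z-cinnamyl system from ionising or isomerising.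

Step 4
Reactants: 6 (Z)-3-(3,4,5-trimethoxyphenyl)prop-2-en-1-yl bromoacetate
Product: 9 (Z)-3-(3,4,5-trimethoxyphenyl)prop-2-en-1-yl diazoacetate, via N-alkylated ditosylhydrazine 7 (not isolated), via glyoxylate tosylhydrazone 8 (not isolated)
Conditions: TsNHNHTs (2 equiv), DBU (5 equiv), THF, 0 °C
Reagents that add atoms: N,N'-ditosylhydrazine, Cc1ccc(cc1)S(=O)(=O)NNS(=O)(=O)c1ccc(C)cc1
Why: In this ditosylhydrazine route to diazoacetates the sulfonyl hydrazide anion displaces bromide and DBU then expels two sulfinate groups in turn (the second in Bamford–Stevens fashion), all at 0 °C so that the Z alkene is not disturbed.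

Step 5
Reactants: 9 (Z)-3-(3,4,5-trimethoxyphenyl)prop-2-en-1-yl diazoacetate
Product: 10 (1S,5R,6S)-6-(3,4,5-trimethoxyphenyl)-3-oxabicyclo[3.1.0]hexan-2-one
Conditions: Rh2(5R-MEPY)4 [dirhodium tetrakis(methyl (5R)-2-oxopyrrolidine-5-carboxylate)] (1 mol%), CH2Cl2, reflux, 9 added by syringe pump over about 10 h
Reagents that add atoms: none
Why: Loss of N2 from 9 at a divalent rhodium centre gives an electrophilic rhodium-bound carbene whose carbon (C4) adds to the tethered alkene in a concerted, asynchronous way, forming C3–C4 and C2–C4 with retention of the Z geometry. The closest known reaction type is the catalytic enantioselective intramolecular cyclopropanation of allylic diazoacetates by chiral dirhodium carboxamidates. The cyclopropane (C2, C3, C4) closes by [2+1] carbene transfer and the five-membered lactone (C4, C5, O, C6, C3) closes in the same event in a 5-exo sense onto the near alkene carbon C3, the short tether forcing cis fusion. C3 and C4 are set by the alkene face that the chiral carboxamidate ligands leave open to the carbene, and C2 follows from stereospecific syn addition to the Z alkene, so the aryl group lies endo. The selectivity needed is enantioface selection, since only C3 is carried to the target; the cis-disubstituted alkene secures it because its aryl group points away from the ligand ester groups in the favoured approach, and slow addition should suppress carbene dimerisation.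

Step 6
Reactants: 10 (1S,5R,6S)-6-(3,4,5-trimethoxyphenyl)-3-oxabicyclo[3.1.0]hexan-2-one
Product: 11 (4R)-4-[(S)-methoxy(3,4,5-trimethoxyphenyl)methyl]oxolan-2-one
Conditions: TfOH (10 mol%), MeOH (10 equiv), HFIP, 0 °C to rt
Reagents that add atoms: methanol, CO
Why: This is a Brønsted-acid-catalysed nucleophilic ring opening of an aryl-donor/carbonyl-acceptor cyclopropane, in which protonation of the lactone carbonyl polarises C2–C4 (the only bond flanked by donor and acceptor and the one aligned with the carbonyl π system), so methanol should attack benzylic C2 with strain release and expected inversion while C3 is untouched.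

Step 7
Reactants: 11 (4R)-4-[(S)-methoxy(3,4,5-trimethoxyphenyl)methyl]oxolan-2-one; 12 3,4,5-trimethoxybenzyl bromide
Product: 14 (3R,4R)-4-[(S)-methoxy(3,4,5-trimethoxyphenyl)methyl]-3-(3,4,5-trimethoxybenzyl)oxolan-2-one, via lithium enolate 13 (not isolated)
Conditions: LiN(SiMe3)2 (1.05 equiv), THF, −78 °C; then 12, DMPU, −78 to −40 °C
Reagents that add atoms: none
Why: Alkylation of a γ-butyrolactone lithium enolate by a benzylic bromide should occur on the face opposite the bulky C3 substituent, setting C4 trans to C3 as is usual for β-substituted butyrolactones.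

Step 8
Reactants: 14 (3R,4R)-4-[(S)-methoxy(3,4,5-trimethoxyphenyl)methyl]-3-(3,4,5-trimethoxybenzyl)oxolan-2-one
Product: 15 (2R,3R)-2-[(S)-methoxy(3,4,5-trimethoxyphenyl)methyl]-3-[(3,4,5-trimethoxyphenyl)methyl]butane-1,4-diol
Conditions: LiAlH4, THF, 0 °C to rt; then H2O, 15% aq. NaOH, H2O
Reagents that add atoms: none
Why: Hydride reduction of the lactone by LiAlH4 gives the 1,4-diol and should leave the benzylic methyl ether, the aryl ethers and both stereocentres untouched.

Step 9
Reactants: 15 (2R,3R)-2-[(S)-methoxy(3,4,5-trimethoxyphenyl)methyl]-3-[(3,4,5-trimethoxyphenyl)methyl]butane-1,4-diol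
Product: 16 [(2S,3R,4R)-2-(3,4,5-trimethoxyphenyl)-4-[(3,4,5-trimethoxyphenyl)methyl]oxolan-3-yl]methanol
Conditions: TfOH (5 mol%), CH2Cl2 (about 0.02 M), −20 to 0 °C; quench with Et3N at full conversion
Reagents that add atoms: none
Why: In this acid-catalysed SN1 etherification the benzylic methyl ether ionises and the C5 hydroxyl captures the C2 cation in a five-membered closure (the C6 hydroxyl could only form an oxetane), and reversible capture should place the aryl group trans to the C3 hydroxymethyl, which sets C2 as S.

**Compound list**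

1 | 5-iodo-1,2,3-trimethoxybenzene | COc1cc(I)cc(OC)c1OC | starting material
2 | prop-2-yn-1-ol (propargyl alcohol) | C#CCO | starting material
3 | 3-(3,4,5-trimethoxyphenyl)prop-2-yn-1-ol | COc1cc(C#CCO)cc(OC)c1OC | intermediate
4 | (Z)-3-(3,4,5-trimethoxyphenyl)prop-2-en-1-ol | COc1cc(/C=C\CO)cc(OC)c1OC | intermediate
5 | bromoacetyl bromide | BrCC(Br)=O | starting material
6 | (Z)-3-(3,4,5-trimethoxyphenyl)prop-2-en-1-yl bromoacetate | COc1cc(/C=C\COC(=O)CBr)cc(OC)c1OC | intermediate
7 | (Z)-3-(3,4,5-trimethoxyphenyl)prop-2-en-1-yl [1,2-bis(4-methylbenzenesulfonyl)hydrazin-1-yl]acetate | COc1cc(/C=C\COC(=O)CN(NS(=O)(=O)c2ccc(C)cc2)S(=O)(=O)c2ccc(C)cc2)cc(OC)c1OC | intermediate (not isolated)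
8 | (Z)-3-(3,4,5-trimethoxyphenyl)prop-2-en-1-yl [2-(4-methylbenzenesulfonyl)hydrazinylidene]acetate (C=N geometry not defined) | COc1cc(/C=C\COC(=O)C=NNS(=O)(=O)c2ccc(C)cc2)cc(OC)c1OC | intermediate (not isolated)
9 | (Z)-3-(3,4,5-trimethoxyphenyl)prop-2-en-1-yl diazoacetate | COc1cc(/C=C\COC(=O)C=[N+]=[N-])cc(OC)c1OC | intermediate
10 | (1S,5R,6S)-6-(3,4,5-trimethoxyphenyl)-3-oxabicyclo[3.1.0]hexan-2-one (cis-fused, aryl endo) | O=C1OC[C@H]2[C@@H]1[C@H]2c1cc(OC)c(OC)c(OC)c1 | intermediate
11 | (4R)-4-[(S)-methoxy(3,4,5-trimethoxyphenyl)methyl]oxolan-2-one | O=C1OC[C@@H](C1)[C@H](OC)c1cc(OC)c(OC)c(OC)c1 | intermediate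
12 | 3,4,5-trimethoxybenzyl bromide | COc1cc(CBr)cc(OC)c1OC | starting material
13 | lithium (4R)-4-[(S)-methoxy(3,4,5-trimethoxyphenyl)methyl]-4,5-dihydrofuran-2-olate | [Li]OC1=C[C@H](CO1)[C@H](OC)c1cc(OC)c(OC)c(OC)c1 | intermediate (not isolated)
14 | (3R,4R)-4-[(S)-methoxy(3,4,5-trimethoxyphenyl)methyl]-3-(3,4,5-trimethoxybenzyl)oxolan-2-one (3,4-trans) | O=C1OC[C@@H]([C@H]1Cc1cc(OC)c(OC)c(OC)c1)[C@H](OC)c1cc(OC)c(OC)c(OC)c1 | intermediate
15 | (2R,3R)-2-[(S)-methoxy(3,4,5-trimethoxyphenyl)methyl]-3-[(3,4,5-trimethoxyphenyl)methyl]butane-1,4-diol | OC[C@@H]([C@H](CO)Cc1cc(OC)c(OC)c(OC)c1)[C@H](OC)c1cc(OC)c(OC)c(OC)c1 | intermediate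
16 | [(2S,3R,4R)-2-(3,4,5-trimethoxyphenyl)-4-[(3,4,5-trimethoxyphenyl)methyl]oxolan-3-yl]methanol (2,3-trans, 3,4-cis) | COc1cc(C[C@H]2CO[C@H](c3cc(OC)c(OC)c(OC)c3)[C@H]2CO)cc(OC)c1OC | target

**Totals and risks**

Total step count: 9. Longest linear sequence: 9 steps (from 1 or 2 to 16); 5 and 12 enter as purchased building blocks.

Steps most likely to fail:

Step 6. The cyclopropane carries only one acceptor, so alcoholysis may be sluggish. Under forcing acid the benzylic cation may instead be intercepted by the electron-rich ring of a second molecule, or lose a proton. Fallback: setting out from 10, the ring is opened by bromide, a far stronger nucleophile than methanol. HBr (33% in AcOH) in CH2Cl2 at 0 °C should give (4R)-4-[bromo(3,4,5-trimethoxyphenyl)methyl]oxolan-2-one F1 as benzylic epimers. Silver-assisted solvolysis of this bromide (Ag2CO3, MeOH, rt) should then give 11, where the route is rejoined.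

Step 9. Substrate and product are both benzylic ethers and ionise at similar rates. Repeated ionisation may therefore leak into Friedel–Crafts closure of C2 onto the neighbouring trimethoxybenzyl ring, or erode the trans selectivity at C2. Fallback: C2 is carried as a phenyl sulfide, so that the cation is generated once, under buffered conditions in which the product ether is inert. Setting out from 10, PhSH with TfOH (10 mol%) in HFIP should give (4R)-4-[(phenylsulfanyl)(3,4,5-trimethoxyphenyl)methyl]oxolan-2-one F2. LiN(SiMe3)2 in THF at −78 °C forms the lithium enolate of the sulfide lactone F3, which with 12 should give (3R,4R)-4-[(phenylsulfanyl)(3,4,5-trimethoxyphenyl)methyl]-3-(3,4,5-trimethoxybenzyl)oxolan-2-one F4. LiAlH4 then gives (2R,3R)-2-[(phenylsulfanyl)(3,4,5-trimethoxyphenyl)methyl]-3-[(3,4,5-trimethoxyphenyl)methyl]butane-1,4-diol F5. S-methylation with MeOTf in CH2Cl2 in the presence of 2,6-di-tert-butyl-4-methylpyridine forms the S-methyl-S-phenylsulfonium triflate of the diol F6. This should ionise and be captured by the C5 hydroxyl, coming back to the route at 16.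

Step 5. Enantioface selection may be insufficient with the trimethoxyaryl Z alkene, or the carbene may dimerise. Fallback: stereocontrol is moved from the catalyst to a resolution. Setting out from 9, achiral Rh2(OAc)4 (1 mol%, CH2Cl2, slow addition) should give the racemic lactone, that is 10 together with its mirror image (1R,5S,6R)-6-(3,4,5-trimethoxyphenyl)-3-oxabicyclo[3.1.0]hexan-2-one F7. Preparative chromatography on a chiral stationary phase returns to the route at 10.

**Further compounds**

F1 | step 6 | (4R)-4-[bromo(3,4,5-trimethoxyphenyl)methyl]oxolan-2-one (epimers at the benzylic carbon) | O=C1OC[C@@H](C1)C(Br)c1cc(OC)c(OC)c(OC)c1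
F2 | step 9 | (4R)-4-[(phenylsulfanyl)(3,4,5-trimethoxyphenyl)methyl]oxolan-2-one (epimers at the benzylic carbon) | O=C1OC[C@@H](C1)C(Sc1ccccc1)c1cc(OC)c(OC)c(OC)c1
F3 | step 9 | lithium (4R)-4-[(phenylsulfanyl)(3,4,5-trimethoxyphenyl)methyl]-4,5-dihydrofuran-2-olate | [Li]OC1=C[C@H](CO1)C(Sc1ccccc1)c1cc(OC)c(OC)c(OC)c1
F4 | step 9 | (3R,4R)-4-[(phenylsulfanyl)(3,4,5-trimethoxyphenyl)methyl]-3-(3,4,5-trimethoxybenzyl)oxolan-2-one | O=C1OC[C@@H]([C@H]1Cc1cc(OC)c(OC)c(OC)c1)C(Sc1ccccc1)c1cc(OC)c(OC)c(OC)c1
F5 | step 9 | (2R,3R)-2-[(phenylsulfanyl)(3,4,5-trimethoxyphenyl)methyl]-3-[(3,4,5-trimethoxyphenyl)methyl]butane-1,4-diol | OC[C@@H]([C@H](CO)Cc1cc(OC)c(OC)c(OC)c1)C(Sc1ccccc1)c1cc(OC)c(OC)c(OC)c1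
F6 | step 9 | S-methyl-S-phenylsulfonium triflate of diol F5 | OC[C@@H]([C@H](CO)Cc1cc(OC)c(OC)c(OC)c1)C([S+](C)c1ccccc1)c1cc(OC)c(OC)c(OC)c1.[O-]S(=O)(=O)C(F)(F)F
F7 | step 5 | (1R,5S,6R)-6-(3,4,5-trimethoxyphenyl)-3-oxabicyclo[3.1.0]hexan-2-one | O=C1OC[C@@H]2[C@H]1[C@@H]2c1cc(OC)c(OC)c(OC)c1
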